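I carried 0.295 M: the even-split concentration Z*, the constant of the first step over that of the second, the level of Z at which free J passes as fast into G as into J.Z.

    J + Z → J.Z (k1 = 0.059 L mol⁻¹ s⁻¹)
    J + 2 Z → G (k2 = 0.20 L² mol⁻² s⁻¹)
    J.Z → X (k3 = 0.013 s⁻¹)

| flask | J | Z | time |
|---|---|---|---|
| winter | 0.20 M | 0.800 equiv | 80 s |
| summer | 0.20 M | 1.50 equiv | 80 s |
| noon | 0.20 M | 3.00 equiv | 80 s |

- a step written with two of one species runs at k times the square of its concentration and takes two of it each time
- "hardly changes" means that all values lie within two and a half points (for a concentration: within two and a half percent of the largest)
- run time (winter): 80 s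

- amount of J.Z at the end, in percent of the J charged for winter, summer, noon, in this order
- the shape of the row from first to last (hardly changes / rises, then falls / falls, then rises / rises all the way / falls all the way)

At any moment, free J splits with odds Z/Z* for G against J.Z. At the start, the common logarithm of these odds was −0.266 in winter, 0.00730 in summer and 0.308 at noon. The branch through J.Z therefore began with 64.8%, 49.6% and 33.0% of the J used. Z falls as the first two steps run and nothing returns it, so each share climbs from there. More Z uses J faster but lowers that share, so I expected the row to rise and then fall, with its top near Z* expressed in equivalents, 1.47. J.Z also passes into X with a half-life of 53.3 s, shorter than the run, and my reckoning by hand went no further than the direction of the row.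

The forecast gave 16.7%, 21.2% and 17.3%, with the shape "rises, then falls", and said of noon: “J is almost gone early, so more J.Z has time to decay and more goes to G”.

The simulation gave 17.1%, 21.8% and 17.7%, with the shape "rises, then falls", and the row turned at 1.8 equiv, above my 1.47.

In the noon flask, Z still stood at 0.316 M at 40.0 s, above Z*, and by then J had fallen to 11.5% while G had reached 53.3%. At 80.0 s Z stood at 0.290 M, and the noon flask had sent 40.6% of its used J through J.Z, above the starting 33.0% and below the 50.4% that Z* gives at that final Z. The winter flask, ending at 0.0528 M of Z, had sent 74.2% of its used J through J.Z, above its starting 64.8% and below the 84.8% that Z* gives at that final Z.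

The numbers are invented; no experiment stands behind them.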